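A leftover first: Saturday's last two readings average 38.9% of G, yet Z is half the charge, so 11 percentage points of it stands unturned at 250 d.

| setting | Saturday's | Friday's | north-east | west | south-west | south-east |
|---|---|---|---|---|---|---|
| Z | 0.80 M | 0.80 M | 0.80 M | 0.80 M | 0.80 M | 0.80 M |
| D | 0.80 M | 0.80 M | 0.80 M | 0.80 M | 0.80 M | 0.80 M |
| Q | 1 equiv | 1.5 equiv | 2.00 equiv | 2.00 equiv | 2.00 equiv | 2.00 equiv |
| E | 0.2 mol% | 0.2 mol% | 0.2 mol% | 0.2 mol% | 0.2 mol% | 0.2 mol% |
| temperature | 15 °C | 48 °C | 60 °C | 30 °C |  | 0 °C |
| remark | run made earlier | run made earlier |  |  | at 60 °C until 4.0 d, from then on at 0 °C |  |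
| time |  |  | 20 d | 20 d | 20 d | 20 d |

- Saturday's (time / d: G / %): 30.0: 26.7; 60.0: 32.0; 100: 35.2; 150: 35.4; 200: 39.1; 250: 38.8
- Friday's (time / d: G / %): 2.50: 22.5; 8.00: 31.3; 10.0: 30.8; 20.0: 33.9; 25.0: 33.0; 40.0: 33.1; 50.0: 35.3

(readings scatter by 1 percentage point)

- E is single-handed; Z and D are mirror images of each other, charged as a racemate, each of them at the stated concentration
- the numbers in the tables scatter by 1 percentage point (one standard deviation)

- the best flask by amount of G, in percent of the Z and D together charged; "all alike" if 1.5 percentage points covers them all (north-east / west / south-west / south-east / all alike)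
- amount of G at the end, in percent of the Z and D together charged, north-east
- amount of G at the end, in percent of the Z and D together charged, west
- amount of G at the end, in percent of the Z and D together charged, south-west
- amount of G at the end, in percent of the Z and D together charged, south-east

Does Friday's run stop too? Yes: its last four readings average 33.8%, lower than Saturday's although it is hotter and holds 1.5 equiv of Q against 1 equiv.

How soon does each run stop? Take the first reading against the run's own plateau and assume an exponential approach. Saturday's run gives 25.9 d and Friday's gives 2.28 d. Call this the stall time, the time in which the gap between G and a run's own plateau shrinks by one e-fold.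

And the new temperatures? Interpolating its logarithm linearly in temperature, I get 0.944 d at 60 °C, 8.60 d at 30 °C and 78.2 d at 0 °C.

The weak spot? The two runs differ in Q as well as in temperature, and each stall time rests on one reading with a scatter of 1 point. So these are readings, good for comparing with the run time and no finer.

So which flask? The crossing is where the stall time equals the 20 d of the run. West's stall time is shorter than its run, and west is cooler than north-east, whose plateau should lie lower. South-east is short of time. I pick west.

And south-west? South-west's hot stage lasts 4.24 stall times, so on an exponential approach I estimate G near the hot plateau at the change. The cold tail then lasts 0.204 stall times. Taking Friday's plateau as the hot stop and half the charge as the ceiling, I reckon a gain of 3 points after the change.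

The forecast gives 33% for north-east, 41.5% for west, 37% for south-west and 19% for south-east, names west as best, and expects a “slow climb” after the cooling in south-west.

The flasks give 35.8% in north-east, 42.1% in west, 30.7% in south-west and 22.6% in south-east, so west is best.

    2 E → J (k = 17.0 L mol⁻¹ h⁻¹, Ea = 84.0 kJ mol⁻¹)
    Q + E + Z → E + G (k = 19.0 L² mol⁻² h⁻¹, Ea = 44.0 kJ mol⁻¹)
    Q + E + D → E + L (k = 6.30 L² mol⁻² h⁻¹, Ea = 65.0 kJ mol⁻¹)
    Q ⇌ X (K = 1.00, k = 0.00960 h⁻¹, Ea = 106 kJ mol⁻¹, ΔH = −64.0 kJ mol⁻¹)
    (constants at 60 °C)

South-west holds G at 30.2% at 4.00 d and 30.7% at the end, with E at 16.1% of its charge at the change and 16.0% at 20.0 d, while J makes up 84.0%. Its cold tail of 0.204 stall times was reckoned at 3 points and gave 0.50 points. South-east, with a stall time of 78.2 d against its run of 20 d, stands at 22.6% at 20.0 d with E at 96.8%, and after 2.56 stall times, at 200 d, its G is 48.3%.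

The readings stem from a simulated flask from invented constants, and the scatter is random.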